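The runs were computed for an exercise; noise was put on by code.

The constants are hidden, so I read from the two earlier runs the one I mean to carry: how fast complex with one exchanged fades once it is made.

the same everywhere: starting complex 0.41 M; protic impurity 0.205 M
- Tuesday's: incoming ligand 0.44 M; leaving ligand 0.82 M; run made earlier
- Friday's: incoming ligand 1.5 M; leaving ligand 0.82 M; run made earlier
- dusk: incoming ligand 0.328 M; leaving ligand 0.820 M; time 25 h
- winter: incoming ligand 0.492 M; leaving ligand 0.820 M; time 25 h
- dawn: incoming ligand 1.02 M; leaving ligand 0.820 M; time 25 h

| Tuesday's: time / h | Tuesday's: complex with one exchanged / % | Friday's: time / h | Friday's: complex with one exchanged / % |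
|---|---|---|---|
| 2.00 | 26.0 | 0.833 | 39.6 |
| 4.00 | 33.3 | 2.50 | 41.7 |
| 6.00 | 34.3 | 4.00 | 33.4 |
| 8.00 | 35.1 | 6.00 | 25.2 |
| 10.0 | 34.9 | 10.0 | 13.1 |
| 12.0 | 36.2 | 12.0 | 10.8 |

(scatter of a reading: 1 percentage point)



* amount of complex with one exchanged at the end, in percent of the starting complex charged, for each flask in turn (dusk, winter, dawn)

Friday's readings fall after 2.50 h, so I take it that a second exchange follows the first. My guess is that the whole charge of protic impurity takes starting complex one for one, which puts my estimated cap on complex with one exchanged at 50.0 % of the charge, and Friday's reading of 41.7 % stays under that. The first exchange then uses one incoming ligand per usable complex, and what remains I call spare ligand, S: 1.30 M on Friday. Friday's readings fall from 41.7 % to 10.8 % at about 0.142 h⁻¹, which gives my reading of the fading constant k, the fall per hour for each mole per litre of spare ligand, 0.110 M⁻¹ h⁻¹.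

Taking S as steady, this is a pseudo-first-order fall, so I reckon the percentage as the cap times exp(−kSt), counted from the start. For Tuesday's flask at 12.0 h, with S = 0.235 M, that gives 36.7 % against the reading 36.2 %. With S = 0.123 M, 0.287 M and 0.815 M, I expect 35.7 % in dusk, 22.7 % in winter and 5.34 % in dawn.

The forecast differs: it gives 23 %, 38 % and 22 %, reasoning that “the protic impurity destroys one equivalent” of incoming ligand.

The flasks give 33.1 %, 24.3 % and 6.47 %.

    complex with one exchanged + incoming ligand ⇌ leaving ligand + complex with two exchanged (K = 0.200, k = 0.00240 M⁻¹ min⁻¹)
    leaving ligand → by-product carried off (k = 0.0310 min⁻¹)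
    starting complex + incoming ligand ⇌ leaving ligand + complex with one exchanged (K = 3.20, k = 0.0130 M⁻¹ min⁻¹)
    protic impurity + starting complex → quenched substrate (k = 0.110 M⁻¹ min⁻¹)

In dusk, taking each forward rate alone, the first exchange takes incoming ligand 34 times as fast as the second at 0.540 h, but 0.50 times as fast at 25.0 h, when, each step taken net, complex with one exchanged is made at 0.491 of the rate at which it is used up. In winter the forward half-life of starting complex, with the other concentrations as charged, is 1.8 h, shorter than the fading half-life ln(2)/(kS) of 22.0 h that I reckon from k, and complex with one exchanged ends at 24.3 %.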